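A flat top of X tempts one to fit a curve through the tops and forget that its height has a budget: the G charged.

| setting | grey | amber | violet | flask |
|---|---|---|---|---|
| Z | 0.64 M | 0.64 M | 0.64 M | 0.64 M |
| G | 0.768 M | 0.768 M | 1.5 M | 0.768 M |
| D | 0.64 M | 2.6 M | 1.28 M | 1.28 M |
| remark | run made earlier | run made earlier | run made earlier |  |
| time |  |  |  | 10 h |

- grey (time / h: X / %, Z / %): 0.500: 25.8, 60.4; 0.833: 31.8, 48.8; 1.50: 35.3, 37.4; 3.00: 37.6, 25.0; 6.00: 35.6, 17.3
- amber (time / h: X / %, Z / %): 0.500: 12.5, 71.7; 0.833: 13.3, 64.5; 1.50: 11.8, 51.8; 3.00: 13.2, 36.2; 6.00: 12.4, 21.7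
- violet (time / h: X / %, Z / %): 0.500: 38.4, 49.6; 0.833: 44.1, 39.2; 1.50: 47.8, 29.9; 3.00: 50.8, 21.0; 6.00: 47.9, 14.6

(each reading ± 0.5 percentage points)



1. the best time, 10 h at the latest, for X
2. the amount of X, in percent of the Z charged, at that time

In amber, X is flat from the first reading, at a mean of 12.6%, so we take G to be shared out early between Z and D. Let G, Z and D be the charges in M. If we hold Z and D at their charges and leave no G over, the top f of X, as a fraction of the Z charged, is

f = G/(Z + S·D)

Amber then gives S = 2.09, the selectivity factor: the pull of D on G over that of Z, mole for mole. As a check, the rule gives 38.8% for grey, whose highest reading is 37.6%, and 45.2% for violet, whose highest is 50.8%, so we trust it only to a few points.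

Now turn the question round. By our rule, G would favour Z if S·D/Z lay below 1, but the flask has

S·D/Z = 4.18

f = 23.2%

The rule gives no time. The forecast said 22.5% at 2 h, adding “The peak is flat, so the time is poorly defined”.

The flask gives 23.4% at 1.88 h.

    G + X → J (k = 1.50 × 10⁻⁵ M⁻¹ s⁻¹)
    Z + G ⇌ X (K = 21.0 M⁻¹, k = 4.20 × 10⁻⁴ M⁻¹ s⁻¹)
    Z ⇌ E (K = 2.80, k = 4.40 × 10⁻⁵ s⁻¹)
    2 Z → L (k = 6.00 × 10⁻⁵ M⁻¹ s⁻¹)
    D + G ⇌ Q (K = 33.0 M⁻¹, k = 8.80 × 10⁻⁴ M⁻¹ s⁻¹)

At 0.160 h in this flask, G goes 3.9 times as fast to Q as to X (forward rates of each step alone). Half of the turnover to Q up to 10 h is done by 0.160 h. J, absent from our rule, stands at 0.180% at the best time and makes no difference to the peak. For the neighbouring flask with 0.32 M of D and its other charges as here, the rule gives 58.7% against a simulated best of 49.2%, and that neighbour still holds 21% of its G at 10 h.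

Readings and results come from a simulation with made-up constants, noise included.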